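**Retrosynthetic overview**

1. Locants: flavone unprimed; flavan O1''–C8a'' (ring A'' = C4a''–C8a''; heterocycle = O1'', C2'', C3'', C4'', C4a'', C8a''); flavan aryl ring triple-primed. Last operations are removal of one pivalate and five benzyl ethers.
2. Key disconnection: the C3–C6'' bond and the C4''–C4a'' bond together. 3-Metallated tri-O-benzylapigenin adds to the carbonyl carbon (future C6'') of spirodienone 8; ionisation of the tertiary dienol makes C4'' migrate from the spiro carbon C8a'' to C4a''. This enlarges the five-membered oxolane (O1'', C2'', C3'', C4'', C8a'') to the six-membered dihydropyran and aromatises ring A''.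
3. Enabling feature: in ring A'' the flavone-bearing C6'' lies between the oxygen-bearing C5'' and C7'' and para to C8a''–O1''. Ring A'' therefore maps onto a 2,6-dioxygenated cyclohexa-2,5-dienone with C6'' as carbonyl carbon and C8a'' as spiro carbon carrying O1'' and C4''; C4a'' and C8'' are equivalent, so the shift can only give the 6-linked 5,7-dioxygenated chroman.
4. 8 comes from phenol–alcohol 7 by oxidative spirocyclisation; 7 from ketone 6 by asymmetric transfer hydrogenation (sets C2''); 6 from aldehyde 2 and ketone 4 by aldol condensation and C=C hydrogenation.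
5. Ring order: both flavone rings are bought with apigenin; the oxolane spiro ring is made in step 6; the dihydropyran arises from it by expansion, together with aromatic ring A'', in step 8.

Key step: step 8

Assumption: the target defines only the C2'' stereocentre; the hindered C3–C6'' axis is taken as configurationally unfixed and is not controlled.

Step 1
Reactants: 1 3,4,5-tris(benzyloxy)benzaldehyde
Product: 2 3,5-bis(benzyloxy)-4-hydroxybenzaldehyde
Conditions: NaSEt (1.1 equiv), DMF, 60 °C; aq. HCl work-up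
Reagents that add atoms: none
Why: Nucleophilic dealkylation (SN2 of thiolate at the benzylic carbon) should select the 4-ether, because only its phenoxide leaving group is conjugated to the para formyl group and its loss relieves the strain of the doubly flanked ether.

Step 2
Reactants: 3 1-(4-hydroxyphenyl)ethanone
Product: 4 4-acetylphenyl pivalate
Conditions: pivaloyl chloride, Et3N, DMAP (cat.), CH2Cl2, 0 °C → rt
Reagents that add atoms: pivaloyl chloride, CC(C)(C)C(=O)Cl
Why: DMAP-catalysed O-acylation installs an electron-poor, hindered ester without α-hydrogen, chosen so that the later benzylic C2''–O1'' bond does not ionise in the cationic key step and the ester resists the organometallic reagent.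

Step 3
Reactants: 2 3,5-bis(benzyloxy)-4-hydroxybenzaldehyde; 4 4-acetylphenyl pivalate
Product: 5 4-[(2E)-3-[3,5-bis(benzyloxy)-4-hydroxyphenyl]prop-2-enoyl]phenyl pivalate
Conditions: BF3·OEt2 (promoter), 1,4-dioxane, rt
Reagents that add atoms: none
Why: Acid-promoted Claisen–Schmidt (aldol) condensation through the boron-bound enol of 4 tolerates the free phenol and the base-labile aryl ester and should give the E-enone after dehydration.

Step 4
Reactants: 5 4-[(2E)-3-[3,5-bis(benzyloxy)-4-hydroxyphenyl]prop-2-enoyl]phenyl pivalate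
Product: 6 4-[3-[3,5-bis(benzyloxy)-4-hydroxyphenyl]propanoyl]phenyl pivalate
Conditions: H2 (1 atm), Pd/C, Ph2S (cat.), EtOAc, rt
Reagents that add atoms: none
Why: Heterogeneous hydrogenation over sulfide-poisoned palladium should saturate the enone C=C while hydrogenolysis of the benzyl ethers and reduction of the aryl ketone are suppressed.

Step 5
Reactants: 6 4-[3-[3,5-bis(benzyloxy)-4-hydroxyphenyl]propanoyl]phenyl pivalate
Product: 7 4-[(1S)-3-[3,5-bis(benzyloxy)-4-hydroxyphenyl]-1-hydroxypropyl]phenyl pivalate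
Conditions: RuCl(p-cymene)[(S,S)-TsDPEN] (1 mol %), HCO2H/Et3N (5:2), EtOAc, 30 °C
Reagents that add atoms: none
Why: Noyori–Ikariya asymmetric transfer hydrogenation of the aryl alkyl ketone, in which the (S,S)-ligand holds the aryl group next to the η6-arene (CH–π contact) so that hydride reaches the Re face and sets the S carbinol centre that becomes C2''.

Step 6
Reactants: 7 4-[(1S)-3-[3,5-bis(benzyloxy)-4-hydroxyphenyl]-1-hydroxypropyl]phenyl pivalate
Product: 8 4-[(2S)-7,9-bis(benzyloxy)-8-oxo-1-oxaspiro[4.5]deca-6,9-dien-2-yl]phenyl pivalate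
Conditions: PhI(OAc)2 (1.05 equiv), (CF3)2CHOH, 0 °C
Reagents that add atoms: none
Why: Oxidative dearomatisation of the phenol by trivalent iodine with 5-exo capture of the para carbon by the tethered secondary hydroxyl (spiroetherification) should give the para-quinol ether; no bond at the stereocentre is touched and the spiro carbon is not stereogenic because its two ring arms are identical.

Step 7
Reactants: 9 apigenin
Product: 10 5,7-bis(benzyloxy)-2-[4-(benzyloxy)phenyl]-4H-chromen-4-one
Conditions: benzyl bromide (excess), K2CO3, DMF, 80 °C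
Reagents that add atoms: benzyl bromide, BrCc1ccccc1
Why: Williamson etherification of all three phenols, the hydrogen-bonded 5-OH needing the excess reagent and heating.

Step 8
Reactants: 10 5,7-bis(benzyloxy)-2-[4-(benzyloxy)phenyl]-4H-chromen-4-one; 8 4-[(2S)-7,9-bis(benzyloxy)-8-oxo-1-oxaspiro[4.5]deca-6,9-dien-2-yl]phenyl pivalate
Product: 14 4-[(2S)-5,7-bis(benzyloxy)-6-{5,7-bis(benzyloxy)-2-[4-(benzyloxy)phenyl]-4-oxo-4H-chromen-3-yl}-3,4-dihydro-2H-chromen-2-yl]phenyl pivalate, via 3-lithioflavone 11 (not isolated), via tertiary dienyl alkoxide 12 (not isolated), via dienyl trifluoroacetate 13 (not isolated)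
Conditions: LiN(iPr)2, THF, −78 °C; CeCl3, −78 °C; then 8, −78 → −40 °C; then (CF3CO)2O, 2,6-lutidine, −40 → 0 °C
Reagents that add atoms: none
Why: LiN(iPr)2 deprotonates 10 at C3 to give 11, which after transmetalation to cerium adds 1,2 to the carbonyl carbon of 8 to give alkoxide 12; trifluoroacetylation gives 13, which ionises to a cyclohexadienyl cation, C4'' then migrates from the spiro carbon C8a'' to the adjacent cationic carbon C4a'' (semipinacol-type 1,2-shift), and loss of the C4a'' proton aromatises ring A''. The closest known reaction types are the 1,2-addition of aryllithium or arylcerium reagents to quinone monoketals and quinol ethers and the ring-enlarging dienol–benzene rearrangement of spirocyclic cyclohexadienols. No ring is closed end to end: the five-membered oxolane is enlarged to the six-membered dihydropyran by the suprafacial [1,2]-shift of C4'', and this is the only ring-forming event. No new stereocentre is formed; C2'' takes part in no bond change and keeps its S configuration, and both epimers at the carbinol carbon converge on the same cation. The step needs 1,2- rather than conjugate addition, which the hard cerium reagent, chelation by the two α-benzyloxy groups and shielding of the β-carbons by the quaternary spiro centre should secure; it needs carbon rather than oxygen migration, which is secured because O1'' stays on C8a'' and turns the rearranged cation into an arenium ion stabilised by three oxygens (O1'', O5'', O7''); and its regiochemistry is fixed because C4a'' and C8'' are constitutionally equivalent in 8. Ionisation of the benzylic C2''–O1'' bond, the one process that could erode the stereocentre, is disfavoured by the electron-poor pivaloyloxy group on the adjacent aryl ring and by the lutidine buffer.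

Step 9
Reactants: 14 4-[(2S)-5,7-bis(benzyloxy)-6-{5,7-bis(benzyloxy)-2-[4-(benzyloxy)phenyl]-4-oxo-4H-chromen-3-yl}-3,4-dihydro-2H-chromen-2-yl]phenyl pivalate
Product: 15 5,7-bis(benzyloxy)-2-[4-(benzyloxy)phenyl]-3-[(2S)-5,7-bis(benzyloxy)-2-(4-hydroxyphenyl)-3,4-dihydro-2H-chromen-6-yl]-4H-chromen-4-one
Conditions: K2CO3 (cat.), MeOH/THF, 0 °C → rt
Reagents that add atoms: none
Why: Base-catalysed transesterification (methanolysis) of the aryl pivalate under mild conditions should leave the benzyl ethers, the flavone and the C2'' stereocentre untouched.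

Step 10
Reactants: 15 5,7-bis(benzyloxy)-2-[4-(benzyloxy)phenyl]-3-[(2S)-5,7-bis(benzyloxy)-2-(4-hydroxyphenyl)-3,4-dihydro-2H-chromen-6-yl]-4H-chromen-4-one
Product: 16 3-[(2S)-5,7-dihydroxy-2-(4-hydroxyphenyl)-3,4-dihydro-2H-chromen-6-yl]-5,7-dihydroxy-2-(4-hydroxyphenyl)-4H-chromen-4-one
Conditions: H2 (1 atm), Pd(OH)2/C, THF/MeOH, rt
Reagents that add atoms: none
Why: Catalytic hydrogenolysis of the five benzyl aryl ethers under neutral conditions avoids the acid- or base-induced opening of the 4'-hydroxyflavan ring that could racemise C2''; the tetrasubstituted flavone C2=C3 bond and the cyclic benzylic ether are not expected to react at ambient pressure.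

**Compound list**

1 | 3,4,5-tris(benzyloxy)benzaldehyde | O=Cc1cc(OCc2ccccc2)c(OCc2ccccc2)c(OCc2ccccc2)c1 | starting material
2 | 3,5-bis(benzyloxy)-4-hydroxybenzaldehyde | O=Cc1cc(OCc2ccccc2)c(O)c(OCc2ccccc2)c1 | intermediate
3 | 1-(4-hydroxyphenyl)ethanone | CC(=O)c1ccc(O)cc1 | starting material
4 | 4-acetylphenyl pivalate | CC(=O)c1ccc(OC(=O)C(C)(C)C)cc1 | intermediate
5 | 4-[(2E)-3-[3,5-bis(benzyloxy)-4-hydroxyphenyl]prop-2-enoyl]phenyl pivalate | O=C(/C=C/c1cc(OCc2ccccc2)c(O)c(OCc2ccccc2)c1)c1ccc(OC(=O)C(C)(C)C)cc1 | intermediate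
6 | 4-[3-[3,5-bis(benzyloxy)-4-hydroxyphenyl]propanoyl]phenyl pivalate | O=C(CCc1cc(OCc2ccccc2)c(O)c(OCc2ccccc2)c1)c1ccc(OC(=O)C(C)(C)C)cc1 | intermediate
7 | 4-[(1S)-3-[3,5-bis(benzyloxy)-4-hydroxyphenyl]-1-hydroxypropyl]phenyl pivalate | Oc1c(OCc2ccccc2)cc(CC[C@@H](c2ccc(OC(=O)C(C)(C)C)cc2)O)cc1OCc1ccccc1 | intermediate
8 | 4-[(2S)-7,9-bis(benzyloxy)-8-oxo-1-oxaspiro[4.5]deca-6,9-dien-2-yl]phenyl pivalate | O=C1C(OCc2ccccc2)=CC2(CC[C@@H](c3ccc(OC(=O)C(C)(C)C)cc3)O2)C=C1OCc1ccccc1 | intermediate
9 | apigenin, 5,7-dihydroxy-2-(4-hydroxyphenyl)-4H-chromen-4-one | O=c1cc(-c2ccc(O)cc2)oc2cc(O)cc(O)c12 | starting material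
10 | 5,7-bis(benzyloxy)-2-[4-(benzyloxy)phenyl]-4H-chromen-4-one | O=c1cc(-c2ccc(OCc3ccccc3)cc2)oc2cc(OCc3ccccc3)cc(OCc3ccccc3)c12 | intermediate
11 | 5,7-bis(benzyloxy)-2-[4-(benzyloxy)phenyl]-3-lithio-4H-chromen-4-one (not isolated) | [Li]c1c(-c2ccc(OCc3ccccc3)cc2)oc2cc(OCc3ccccc3)cc(OCc3ccccc3)c2c1=O | intermediate
12 | tertiary dienyl alkoxide from 1,2-addition, drawn as the lithium salt, (2S), both epimers at the carbinol carbon (not isolated) | [Li]OC1(c2c(-c3ccc(OCc4ccccc4)cc3)oc3cc(OCc4ccccc4)cc(OCc4ccccc4)c3c2=O)C(OCc2ccccc2)=CC2(CC[C@@H](c3ccc(OC(=O)C(C)(C)C)cc3)O2)C=C1OCc1ccccc1 | intermediate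
13 | trifluoroacetate of the tertiary dienol, (2S), both epimers at the carbinol carbon (not isolated) | FC(F)(F)C(=O)OC1(c2c(-c3ccc(OCc4ccccc4)cc3)oc3cc(OCc4ccccc4)cc(OCc4ccccc4)c3c2=O)C(OCc2ccccc2)=CC2(CC[C@@H](c3ccc(OC(=O)C(C)(C)C)cc3)O2)C=C1OCc1ccccc1 | intermediate
14 | 4-[(2S)-5,7-bis(benzyloxy)-6-{5,7-bis(benzyloxy)-2-[4-(benzyloxy)phenyl]-4-oxo-4H-chromen-3-yl}-3,4-dihydro-2H-chromen-2-yl]phenyl pivalate | O=c1c(-c2c(OCc3ccccc3)cc3c(c2OCc2ccccc2)CC[C@@H](c2ccc(OC(=O)C(C)(C)C)cc2)O3)c(-c2ccc(OCc3ccccc3)cc2)oc2cc(OCc3ccccc3)cc(OCc3ccccc3)c12 | intermediate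
15 | 5,7-bis(benzyloxy)-2-[4-(benzyloxy)phenyl]-3-[(2S)-5,7-bis(benzyloxy)-2-(4-hydroxyphenyl)-3,4-dihydro-2H-chromen-6-yl]-4H-chromen-4-one | O=c1c(-c2c(OCc3ccccc3)cc3c(c2OCc2ccccc2)CC[C@@H](c2ccc(O)cc2)O3)c(-c2ccc(OCc3ccccc3)cc2)oc2cc(OCc3ccccc3)cc(OCc3ccccc3)c12 | intermediate
16 | 3-[(2S)-5,7-dihydroxy-2-(4-hydroxyphenyl)-3,4-dihydro-2H-chromen-6-yl]-5,7-dihydroxy-2-(4-hydroxyphenyl)-4H-chromen-4-one | O=c1c(-c2c(O)cc3c(c2O)CC[C@@H](c2ccc(O)cc2)O3)c(-c2ccc(O)cc2)oc2cc(O)cc(O)c12 | target

**Step count and risks**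

Total step count: 10. Longest linear sequence: 8 steps (1, 3, 4, 5, 6, 8, 9, 10).

Steps most likely to fail:

Step 8. The hindered organometallic may fail to add to the carbonyl flanked by two benzyloxy groups, or may add in conjugate fashion or to the pivalate, so that the dienol never forms. Fallback (ring expansion first, C–C bond by cross-coupling): from 8, BF3·OEt2 in CH2Cl2 at −20 °C should trigger the dienone–phenol rearrangement, with the same 1,2-shift of C4'', to 4-[(2S)-5,7-bis(benzyloxy)-6-hydroxy-3,4-dihydro-2H-chromen-2-yl]phenyl pivalate F1. Triflation (Tf2O, pyridine, CH2Cl2, 0 °C) would give the aryl triflate F2, and Miyaura borylation (B2pin2, Pd(OAc)2, XPhos, KOAc, dioxane, 90 °C) the pinacol boronate F3. In parallel 10 would be iodinated at C3 (LiN(iPr)2, THF, −78 °C; then I2) to 5,7-bis(benzyloxy)-2-[4-(benzyloxy)phenyl]-3-iodo-4H-chromen-4-one F4. Suzuki–Miyaura coupling of F3 with F4 (Pd(OAc)2, SPhos, K3PO4, toluene/H2O, 90 °C) comes back to the route at 14.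

Step 6. The oxidised phenol may be captured at a benzyloxy-bearing ortho carbon by acetate or solvent, or may tautomerise to the quinone methide, instead of closing the spiro ring at the para carbon. Fallback (oxygen first, ring closure by substitution): from 6, transfer hydrogenation with RuCl(p-cymene)[(R,R)-TsDPEN] and HCO2H/Et3N would give the enantiomeric alcohol 4-[(1R)-3-[3,5-bis(benzyloxy)-4-hydroxyphenyl]-1-hydroxypropyl]phenyl pivalate F5. Oxidation with KHSO5 (as 2KHSO5·KHSO4·K2SO4) and NaHCO3 in MeCN/H2O, then Na2S2O3, would give the para-quinol 4-[(1R)-3-[3,5-bis(benzyloxy)-1-hydroxy-4-oxocyclohexa-2,5-dien-1-yl]-1-hydroxypropyl]phenyl pivalate F6. Selective mesylation of the secondary benzylic hydroxyl (MsCl, Et3N, CH2Cl2, −20 °C) would give the mesylate F7. NaH in THF at 0 °C should then close the oxolane by intramolecular Williamson substitution with inversion at the benzylic carbon, which comes back to the route at 8.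

Step 1. The thiolate may also cleave the meta benzyl ethers or react further, so that mixtures of phenols result. Fallback (protecting-group relay through the triol): from 1, BCl3 in CH2Cl2 at −78 °C would remove all three benzyl groups to give 3,4,5-trihydroxybenzaldehyde F8. The most acidic 4-hydroxyl would be allylated selectively (allyl bromide, NaHCO3, DMF, rt) to 4-(allyloxy)-3,5-dihydroxybenzaldehyde F9, and benzylation (benzyl bromide, K2CO3, DMF) would give 4-(allyloxy)-3,5-bis(benzyloxy)benzaldehyde F10. Tsuji–Trost deallylation with Pd(PPh3)4 and morpholine in THF comes back to the route at 2.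

**Further compounds**

F1 | step 8 | 4-[(2S)-5,7-bis(benzyloxy)-6-hydroxy-3,4-dihydro-2H-chromen-2-yl]phenyl pivalate | Oc1c(OCc2ccccc2)cc2c(c1OCc1ccccc1)CC[C@@H](c1ccc(OC(=O)C(C)(C)C)cc1)O2
F2 | step 8 | 4-[(2S)-5,7-bis(benzyloxy)-6-(trifluoromethylsulfonyloxy)-3,4-dihydro-2H-chromen-2-yl]phenyl pivalate | O=S(=O)(Oc1c(OCc2ccccc2)cc2c(c1OCc1ccccc1)CC[C@@H](c1ccc(OC(=O)C(C)(C)C)cc1)O2)C(F)(F)F
F3 | step 8 | 4-[(2S)-5,7-bis(benzyloxy)-6-(4,4,5,5-tetramethyl-1,3,2-dioxaborolan-2-yl)-3,4-dihydro-2H-chromen-2-yl]phenyl pivalate | CC1(C)OB(c2c(OCc3ccccc3)cc3c(c2OCc2ccccc2)CC[C@@H](c2ccc(OC(=O)C(C)(C)C)cc2)O3)OC1(C)C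
F4 | step 8 | 5,7-bis(benzyloxy)-2-[4-(benzyloxy)phenyl]-3-iodo-4H-chromen-4-one | O=c1c(I)c(-c2ccc(OCc3ccccc3)cc2)oc2cc(OCc3ccccc3)cc(OCc3ccccc3)c12
F5 | step 6 | 4-[(1R)-3-[3,5-bis(benzyloxy)-4-hydroxyphenyl]-1-hydroxypropyl]phenyl pivalate | Oc1c(OCc2ccccc2)cc(CC[C@H](c2ccc(OC(=O)C(C)(C)C)cc2)O)cc1OCc1ccccc1
F6 | step 6 | 4-[(1R)-3-[3,5-bis(benzyloxy)-1-hydroxy-4-oxocyclohexa-2,5-dien-1-yl]-1-hydroxypropyl]phenyl pivalate | O=C1C(OCc2ccccc2)=CC(O)(CC[C@H](c2ccc(OC(=O)C(C)(C)C)cc2)O)C=C1OCc1ccccc1
F7 | step 6 | 4-[(1R)-3-[3,5-bis(benzyloxy)-1-hydroxy-4-oxocyclohexa-2,5-dien-1-yl]-1-(methylsulfonyloxy)propyl]phenyl pivalate | O=C1C(OCc2ccccc2)=CC(O)(CC[C@H](c2ccc(OC(=O)C(C)(C)C)cc2)OS(C)(=O)=O)C=C1OCc1ccccc1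
F8 | step 1 | 3,4,5-trihydroxybenzaldehyde | O=Cc1cc(O)c(O)c(O)c1
F9 | step 1 | 4-(allyloxy)-3,5-dihydroxybenzaldehyde | O=Cc1cc(O)c(OCC=C)c(O)c1
F10 | step 1 | 4-(allyloxy)-3,5-bis(benzyloxy)benzaldehyde | O=Cc1cc(OCc2ccccc2)c(OCC=C)c(OCc2ccccc2)c1
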